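**Plan**
- Retrosynthetic cuts: (i) the bond between the side-chain CH2 and ring carbon C-4 of the triketone, and in the same operation (ii) the cyclopentane C1–C2 bond (aldol). This leads to 3-isopropenyl-6-oxoheptanal, which is limonene with its ring C=C cleaved. Then (iii) the C6–prenyl bond and (iv) the ring–acyl bond of the triketone, back to 2-methylphloroglucinol.
- Enabling feature: the CH2 lies between a carbon acid (ring C-4, flanked by the enolised C-3 and C-5) and cyclopentane C-1, which is β to the tertiary carbinol C-2. Read backwards, the CH2 is an aldehyde carbon and C1–C2 is an aldol bond.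
- Forward order: the limonene ring is opened by ozonolysis. Separately the flat phloroglucinol ring is acylated, blocked with chlorine, dearomatized by prenylation at the methyl-bearing carbon and dechlorinated. The last step closes the cyclopentane and joins the halves.
- Stereochemistry: cyclopentane C-5 comes from (S)-limonene; C-1 and C-2 are set in the aldol ring closure (substrate control, matched D-proline). The acyl α-carbon comes from (R)-2-methylbutanoic acid. The quaternary C-6 is set by face-selective prenylation under a chiral phase-transfer catalyst.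

Key step: step 6

Remark: locants and CIP descriptors of the dearomatized ring refer to the 3,5-dihydroxycyclohexa-2,4-dien-1-one tautomer written in the SMILES; the tautomers interconvert freely. (S)-Limonene, 2-methylphloroglucinol and (R)-2-methylbutanoic acid are taken as commercial.

**Step 1**
Reactants: 1 (S)-(−)-limonene
Product: 2 (3S)-6-oxo-3-(prop-1-en-2-yl)heptanal
Conditions: O3 (1.0 equiv), CH2Cl2/MeOH, −78 °C; then Me2S, −78 °C → rt
Reagents that add atoms: ozone, [O-][O+]=O
Why: Ozone is electrophilic and adds much faster to the trisubstituted ring alkene than to the 1,1-disubstituted isopropenyl group, so one equivalent at −78 °C with reductive work-up (Criegee ozonolysis) should cleave only the ring C1=C2 bond and leave the C4 stereocentre, which becomes C3 of 2, untouched.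

**Step 2**
Reactants: 3 2-methylphloroglucinol (2,4,6-trihydroxytoluene); 4 (R)-2-methylbutanoic acid
Product: 6 (2R)-2-methyl-1-(2,4,6-trihydroxy-3-methylphenyl)butan-1-one, via acid chloride 5 (not isolated)
Conditions: 4, (COCl)2, cat. DMF, CH2Cl2, 0 °C → rt; then 3, AlCl3 (3.5 equiv), PhNO2/CH2Cl2, 0 °C → rt
Reagents that add atoms: none
Why: Friedel–Crafts acylation: the two free positions of 3 are equivalent and the first acyl group deactivates the ring towards a second one, so a single ketone should form, and the low temperature is chosen to keep the α-stereocentre of the acid chloride.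

**Step 3**
Reactants: 6 (2R)-2-methyl-1-(2,4,6-trihydroxy-3-methylphenyl)butan-1-one
Product: 7 (2R)-1-(3-chloro-2,4,6-trihydroxy-5-methylphenyl)-2-methylbutan-1-one
Conditions: SO2Cl2 (1.0 equiv), CH2Cl2/Et2O, 0 °C
Reagents that add atoms: sulfuryl chloride, O=S(=O)(Cl)Cl
Why: Electrophilic aromatic chlorination at the only remaining ring C–H (between two hydroxyls) should be fast and selective with one equivalent; the chlorine is a temporary blocking group that stops the later prenylation from occurring at this carbon with rearomatization.

**Step 4**
Reactants: 7 (2R)-1-(3-chloro-2,4,6-trihydroxy-5-methylphenyl)-2-methylbutan-1-one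
Product: 8 (6R)-4-chloro-3,5-dihydroxy-6-methyl-2-[(2R)-2-methylbutanoyl]-6-(3-methylbut-2-en-1-yl)cyclohexa-2,4-dien-1-one
Conditions: prenyl bromide (1.1 equiv), N-(9-anthracenylmethyl)-O-allylcinchonidinium or -cinchoninium bromide (10 mol%, pseudo-enantiomer chosen for 6R), CsOH·H2O (2.2 equiv), toluene/CH2Cl2, −50 °C
Reagents that add atoms: prenyl bromide (1-bromo-3-methylbut-2-ene), CC(C)=CCBr
Why: Proposed new method: deprotonation of 7 gives a delocalised phenoxide in which the methyl-bearing carbon (flanked by two oxygens, no acceptor or halogen on it) is the most nucleophilic carbon, so SN2 attack on prenyl bromide there dearomatizes the ring, while the chlorine has removed the C–H position and lowers the nucleophilicity of its own carbon; the tight ion pair with the Cinchona ammonium cation covers one face of the flat anion, whose two flanks differ strongly (hydrogen-bond-chelated acyl versus chlorine), so the prenyl group should enter from the open face and set C-6; the closest known reaction types are the base-mediated geminal prenylation of acylphloroglucinols, the Cinchona phase-transfer-catalysed enantioselective alkylative dearomatization of acylphloroglucinols with Michael acceptors, and phase-transfer asymmetric alkylation with allylic bromides.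

**Step 5**
Reactants: 8 (6R)-4-chloro-3,5-dihydroxy-6-methyl-2-[(2R)-2-methylbutanoyl]-6-(3-methylbut-2-en-1-yl)cyclohexa-2,4-dien-1-one
Product: 9 (6R)-3,5-dihydroxy-6-methyl-2-[(2R)-2-methylbutanoyl]-6-(3-methylbut-2-en-1-yl)cyclohexa-2,4-dien-1-one
Conditions: Zn dust, AcOH, THF, rt
Reagents that add atoms: none
Why: Zinc reduces the C–Cl bond of the 2-chloro-1,3-dicarbonyl unit (α-halo ketone reduction through a zinc enolate that acetic acid protonates), which removes the blocking group without touching the prenyl alkene, the acyl group or either stereocentre.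

**Step 6**
Reactants: 2 (3S)-6-oxo-3-(prop-1-en-2-yl)heptanal; 9 (6R)-3,5-dihydroxy-6-methyl-2-[(2R)-2-methylbutanoyl]-6-(3-methylbut-2-en-1-yl)cyclohexa-2,4-dien-1-one
Product: 12 (6R)-4-{[(1R,2S,5S)-2-hydroxy-2-methyl-5-(prop-1-en-2-yl)cyclopentyl]methyl}-3,5-dihydroxy-6-methyl-2-[(2R)-2-methylbutanoyl]-6-(3-methylbut-2-en-1-yl)cyclohexa-2,4-dien-1-one, via hydroxy aldehyde 10 (not isolated), via alkylidene triketone 11 (not isolated)
Conditions: 2, D-proline (20 mol%), DMF, 4 °C → rt; then 9 (1.0 equiv), Hantzsch ester (diethyl 2,6-dimethyl-1,4-dihydropyridine-3,5-dicarboxylate, 1.2 equiv), CH2Cl2, rt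
Reagents that add atoms: none
Why: D-proline condenses with the aldehyde of 2 (far faster than with the methyl ketone) to give an enamine whose α-carbon adds to the ketone carbonyl in a 5-(enolexo)-exo-trig aldolization that closes the cyclopentane and gives 10; the same amine then activates the new aldehyde as an iminium ion, which is attacked by C-4 of 9 (the only unsubstituted ring carbon, flanked by two enolised carbonyls), and loss of the amine gives alkylidene 11, whose exocyclic C=C is reduced at once by conjugate hydride transfer from the Hantzsch ester. The closest known reaction types are the proline-catalysed 5-enolexo aldolization of keto-aldehydes and the amine/Hantzsch ester three-component reductive alkylation of cyclic 1,3-diones (Knoevenagel condensation–transfer hydrogenation). C-1 of the cyclopentane should be set trans to the isopropenyl group by the limonene-derived stereocentre (pseudo-equatorial substituents in the ring-forming transition state, reinforced by the matched enamine face of D-proline), and C-2 with hydroxyl cis to formyl by the acid-bridged, hydrogen-bonded transition state typical of 5-enolexo closures; this isomer, with the formyl group trans to both the isopropenyl and the C-2 methyl group, is also the one favoured if the aldol equilibrates. No stereocentre is formed at the new CH2–C bond, and C-6 and the acyl α-carbon of 9 are not touched under these near-neutral conditions. The step needs aldehyde-donor over ketone-donor aldol selectivity (secured by secondary-amine catalysis), C- over O-alkylation and mono-alkylation (secured by the Knoevenagel mode and the single free ring carbon of 9), and reduction faster than retro-aldol or β-elimination of the tertiary hydroxyl (secured by adding 9 and the hydride donor only after ring closure, so that 11 is trapped as it forms).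

**Compound list**
1 | (S)-(−)-limonene | CC1=CC[C@H](CC1)C(C)=C | starting material
2 | (3S)-6-oxo-3-(prop-1-en-2-yl)heptanal | C=C(C)[C@H](CC=O)CCC(C)=O | intermediate
3 | 2-methylphloroglucinol (2,4,6-trihydroxytoluene) | Cc1c(O)cc(O)cc1O | starting material
4 | (R)-2-methylbutanoic acid | CC[C@@H](C)C(=O)O | starting material
5 | (R)-2-methylbutanoyl chloride | CC[C@@H](C)C(Cl)=O | intermediate (not isolated)
6 | (2R)-2-methyl-1-(2,4,6-trihydroxy-3-methylphenyl)butan-1-one | CC[C@@H](C)C(=O)c1c(O)cc(O)c(C)c1O | intermediate
7 | (2R)-1-(3-chloro-2,4,6-trihydroxy-5-methylphenyl)-2-methylbutan-1-one | CC[C@@H](C)C(=O)c1c(O)c(Cl)c(O)c(C)c1O | intermediate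
8 | (6R)-4-chloro-3,5-dihydroxy-6-methyl-2-[(2R)-2-methylbutanoyl]-6-(3-methylbut-2-en-1-yl)cyclohexa-2,4-dien-1-one | ClC1=C(O)[C@@](C)(CC=C(C)C)C(=O)C(C(=O)[C@H](C)CC)=C1O | intermediate
9 | (6R)-3,5-dihydroxy-6-methyl-2-[(2R)-2-methylbutanoyl]-6-(3-methylbut-2-en-1-yl)cyclohexa-2,4-dien-1-one | C1=C(O)[C@@](C)(CC=C(C)C)C(=O)C(C(=O)[C@H](C)CC)=C1O | intermediate
10 | (1R,2S,5S)-2-hydroxy-2-methyl-5-(prop-1-en-2-yl)cyclopentane-1-carbaldehyde | C=C(C)[C@H]1CC[C@](C)(O)[C@@H]1C=O | intermediate (not isolated)
11 | Knoevenagel alkylidene: C-4 of 9 joined by an exocyclic C=CH bond to C-1 of the cyclopentane of 10 (alkene geometry not defined) | C=C(C)[C@H]1CC[C@](C)(O)[C@@H]1C=C1C(=O)[C@@](C)(CC=C(C)C)C(=O)C(C(=O)[C@H](C)CC)=C1O | intermediate (not isolated)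
12 | (6R)-4-{[(1R,2S,5S)-2-hydroxy-2-methyl-5-(prop-1-en-2-yl)cyclopentyl]methyl}-3,5-dihydroxy-6-methyl-2-[(2R)-2-methylbutanoyl]-6-(3-methylbut-2-en-1-yl)cyclohexa-2,4-dien-1-one | C=C(C)[C@H]1CC[C@](C)(O)[C@@H]1CC1=C(O)[C@@](C)(CC=C(C)C)C(=O)C(C(=O)[C@H](C)CC)=C1O | target

**Totals**
Total step count: 6. Longest linear sequence: 5 steps (steps 2, 3, 4, 5, 6, from 3 and 4 to 12); the limonene branch is step 1 and joins at step 6.

**Steps most likely to fail**

Step 4 (labelled step). The risk is poor discrimination between the two faces of the planar anion by the chiral cation, together with some prenylation on oxygen or at the chlorine-bearing carbon. Fallback with known chemistry, setting out from 7: prenyl bromide with NaOMe in MeOH at 0 °C, without a chiral catalyst, is the ordinary alkylative dearomatization. It should give 8 together with its C-6 epimer, (6S)-4-chloro-3,5-dihydroxy-6-methyl-2-[(2R)-2-methylbutanoyl]-6-(3-methylbut-2-en-1-yl)cyclohexa-2,4-dien-1-one F1. Because the acyl stereocentre is fixed, the two are diastereomers and are separated by preparative HPLC. Face control by a catalyst is thus replaced by physical separation, and the route is rejoined at 8 before step 5.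

Step 6. The risk is loss of the tertiary hydroxyl by β-elimination, or reversal of the aldol with alkylation by the open-chain aldehyde, before the hydride transfer takes place. The fallback sets out from 2 and runs the sequence in stages with the hydroxyl protected. The D-proline aldolization is run alone and 10 is isolated. Silylation with TESOTf and 2,6-lutidine in CH2Cl2 at −78 °C gives (1R,2S,5S)-2-methyl-5-(prop-1-en-2-yl)-2-(triethylsilyloxy)cyclopentane-1-carbaldehyde F2, in which retro-aldol is impossible and elimination is slowed. Reductive alkylation of 9 with F2 (Hantzsch ester, cat. proline, CH2Cl2, rt) gives the triethylsilyl ether of 12 F3. Desilylation with HF·pyridine in THF at 0 °C returns to the route at 12.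

Step 2. The risk is partial racemization of the acyl α-stereocentre through enolisation or ketene formation of the acid chloride under AlCl3. The fallback sets out from 3 and 4 and replaces electrophilic acylation by an aryllithium addition. Compound 3 with MOMCl and i-Pr2NEt gives 1,3,5-tris(methoxymethoxy)-2-methylbenzene F4. Compound 4 with MeNHOMe·HCl, EDC and HOBt gives the Weinreb amide (2R)-N-methoxy-N,2-dimethylbutanamide F5. Lithiation of F4 with n-BuLi in THF at 0 °C, between two OMOM groups, gives [2,4,6-tris(methoxymethoxy)-3-methylphenyl]lithium F6. Addition of F6 to F5 at −78 °C gives (2R)-2-methyl-1-[2,4,6-tris(methoxymethoxy)-3-methylphenyl]butan-1-one F7. HCl in MeOH at rt removes the MOM groups and returns to the route at 6.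

**Further compounds**
F1 | step 4 | (6S)-4-chloro-3,5-dihydroxy-6-methyl-2-[(2R)-2-methylbutanoyl]-6-(3-methylbut-2-en-1-yl)cyclohexa-2,4-dien-1-one | ClC1=C(O)[C@](C)(CC=C(C)C)C(=O)C(C(=O)[C@H](C)CC)=C1O
F2 | step 6 | (1R,2S,5S)-2-methyl-5-(prop-1-en-2-yl)-2-(triethylsilyloxy)cyclopentane-1-carbaldehyde | C=C(C)[C@H]1CC[C@](C)(O[Si](CC)(CC)CC)[C@@H]1C=O
F3 | step 6 | triethylsilyl ether of 12 at the tertiary hydroxyl | C=C(C)[C@H]1CC[C@](C)(O[Si](CC)(CC)CC)[C@@H]1CC1=C(O)[C@@](C)(CC=C(C)C)C(=O)C(C(=O)[C@H](C)CC)=C1O
F4 | step 2 | 1,3,5-tris(methoxymethoxy)-2-methylbenzene | Cc1c(OCOC)cc(OCOC)cc1OCOC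
F5 | step 2 | (2R)-N-methoxy-N,2-dimethylbutanamide | CC[C@@H](C)C(=O)N(C)OC
F6 | step 2 | [2,4,6-tris(methoxymethoxy)-3-methylphenyl]lithium | [Li]c1c(OCOC)cc(OCOC)c(C)c1OCOC
F7 | step 2 | (2R)-2-methyl-1-[2,4,6-tris(methoxymethoxy)-3-methylphenyl]butan-1-one | CC[C@@H](C)C(=O)c1c(OCOC)cc(OCOC)c(C)c1OCOC
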